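Ring B is a benzene ring whose only carbon substituent is the C1'–C2 bond and whose oxygens sit para at C2' and C5'. The route disconnects it into a 2,5-dioxygenated furan and the two carbons of an ethynyl group on chromone C2. One operation, a Diels–Alder addition followed by loss of disiloxane, forms C1'–C2' and C6'–C5' and delivers ring B as a 1,4-benzoquinone with both oxygens in place. Its precursor is the fully assembled chromone (rings A and C) carrying the four ring A methoxy groups, a benzyl ether at O3 and a terminal alkyne at C2. Hydrogenation and one BCl3 step then finish the target.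

Key step: step 7

Remark: the target has no stereocentre, so no stereocontrol is needed; compounds 6 and 10 and the Ohira–Bestmann reagent are taken as purchased.

Step 1
Reactants: 1 1,2,3,4-tetramethoxybenzene
Product: 4 2,3,4,5-tetramethoxyphenol, via aryllithium 2 (not isolated), via aryl borate complex 3 (not isolated)
Conditions: n-BuLi, TMEDA, THF, 0 °C; B(OMe)3, −78 °C → rt; AcOH, 30% aq. H2O2, 0 °C → rt
Reagents that add atoms: hydrogen peroxide, OO
Why: Directed ortho-metalation beside a methoxy group (the two ring C–H positions are equivalent), borylation and oxidative 1,2-aryl shift from boron to oxygen make up the standard one-pot arene hydroxylation and should give a single phenol.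

Step 2
Reactants: 4 2,3,4,5-tetramethoxyphenol
Product: 5 1,2,3,4-tetramethoxy-5-(methoxymethoxy)benzene
Conditions: MOMCl, iPr2NEt, CH2Cl2, 0 °C → rt
Reagents that add atoms: chloromethyl methyl ether, COCCl
Why: O-Alkylation of the phenol (MOM protection) masks the acidic OH and supplies a second directing group for the next metalation.

Step 3
Reactants: 5 1,2,3,4-tetramethoxy-5-(methoxymethoxy)benzene, 6 2-(benzyloxy)-N-methoxy-N-methylacetamide
Product: 9 2-(benzyloxy)-1-[2-(methoxymethoxy)-3,4,5,6-tetramethoxyphenyl]ethan-1-one, via aryllithium 7 (not isolated), via lithium hemiaminal adduct 8 (not isolated)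
Conditions: n-BuLi, THF, −78 → 0 °C; 6, −78 → 0 °C; AcOH, then H2O
Reagents that add atoms: none
Why: Directed ortho-metalation at the only ring C–H left, flanked by OMOM and OMe, followed by Weinreb ketone synthesis, whose chelated tetrahedral adduct prevents over-addition, should give the aryl ketone with the benzyloxy carbon already in place.

Step 4
Reactants: 9 2-(benzyloxy)-1-[2-(methoxymethoxy)-3,4,5,6-tetramethoxyphenyl]ethan-1-one, 10 ethyl 2,2-diethoxyacetate
Product: 13 3-(benzyloxy)-5,6,7,8-tetramethoxy-4-oxo-4H-chromene-2-carbaldehyde, via diketone acetal 11 (not isolated), via chromone acetal 12 (not isolated)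
Conditions: LiN(SiMe3)2 (2.2 equiv), THF, −78 °C; 10, −78 °C → rt; then 3 M aq. HCl, THF, 55 °C
Reagents that add atoms: water, O
Why: Crossed Claisen condensation of the ketone enolate with the poorly enolisable dialkoxy ester gives the 1,3-diketone, and dilute acid then removes the MOM group, closes the pyranone by cyclodehydration and hydrolyses the acetal, while the benzyl ether and the aryl methyl ethers should survive.

Step 5
Reactants: 13 3-(benzyloxy)-5,6,7,8-tetramethoxy-4-oxo-4H-chromene-2-carbaldehyde
Product: 15 3-(benzyloxy)-2-ethynyl-5,6,7,8-tetramethoxy-4H-chromen-4-one, via diazoalkene 14 (not isolated)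
Conditions: dimethyl (1-diazo-2-oxopropyl)phosphonate, K2CO3, MeOH/THF, 0 °C → rt
Reagents that add atoms: dimethyl (1-diazo-2-oxopropyl)phosphonate, CC(=O)C(=[N+]=[N-])P(=O)(OC)OC
Why: Ohira–Bestmann homologation (olefination to the diazoalkene, loss of N2 and 1,2-hydrogen shift) converts the aldehyde into the terminal alkyne, and it is run cold and briefly because the chromone is sensitive to methoxide.

Step 6
Reactants: 16 succinic anhydride
Product: 17 2,5-bis(trimethylsilyloxy)furan
Conditions: Me3SiCl, Et3N, ZnCl2 (cat.), MeCN, rt; distillation under reduced pressure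
Reagents that add atoms: chlorotrimethylsilane, C[Si](C)(C)Cl
Why: Double enol silylation of the anhydride is the standard preparation of this diene, which is distilled and used fresh because it is moisture-sensitive.

Step 7
Reactants: 15 3-(benzyloxy)-2-ethynyl-5,6,7,8-tetramethoxy-4H-chromen-4-one, 17 2,5-bis(trimethylsilyloxy)furan
Product: 19 2-[3-(benzyloxy)-5,6,7,8-tetramethoxy-4-oxo-4H-chromen-2-yl]-1,4-benzoquinone, via oxanorbornadiene adduct 18 (not isolated)
Conditions: 17 (1.2 equiv, in portions), toluene, 80 °C; then 5% aq. citric acid, THF, 0 °C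
Reagents that add atoms: none
Why: The electron-rich diene 17 should add through its C2 and C5 across the terminal alkyne of 15, whose LUMO is lowered by conjugation through C2=C3 to the C4 carbonyl (a vinylogous ynone), in a concerted, asynchronous normal-demand Diels–Alder reaction that gives the bis(silyloxy)oxanorbornadiene 18. The oxygen bridge then opens by C–O heterolysis pushed by a bridgehead silyloxy lone pair and silyl transfer expels hexamethyldisiloxane, so that the former furan carbons C2 and C5 become the quinone carbonyls C2' and C5'; the mild acid wash completes this collapse. The closest known reaction type is the benzannulation of 2,5-bis(silyloxy)furans with acetylenic esters and other activated alkynes to p-quinones. Ring B closes as a six-membered carbocycle by an intermolecular [4+2] cycloaddition forming C1'–C2' and C6'–C5', and no stereocentre remains because the bridgehead centres of racemic 18 are lost on fragmentation. The symmetric diene removes any regiochemical question, and the alkyne should be preferred over the C2=C3 double bond because the latter is tetrasubstituted, donor-substituted and sterically shielded. The released quinone is itself a dienophile and nothing in the substrate protects it, so the diene is dosed in portions and not kept in excess; this is the main risk of the step.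

Step 8
Reactants: 19 2-[3-(benzyloxy)-5,6,7,8-tetramethoxy-4-oxo-4H-chromen-2-yl]-1,4-benzoquinone
Product: 21 2-(2,5-dihydroxyphenyl)-3-hydroxy-5,6,7,8-tetramethoxy-4H-chromen-4-one, via benzyl-protected hydroquinone 20 (not isolated)
Conditions: H2 (1 atm), 10% Pd/C, EtOAc/MeOH, rt
Reagents that add atoms: none
Why: Catalytic hydrogenation reduces the quinone to the hydroquinone at once and then cleaves the O3 benzyl ether by hydrogenolysis, while the pyranone C2=C3 bond and the methyl ethers should be untouched under these mild conditions.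

Step 9
Reactants: 21 2-(2,5-dihydroxyphenyl)-3-hydroxy-5,6,7,8-tetramethoxy-4H-chromen-4-one
Product: 22 2-(2,5-dihydroxyphenyl)-3,5-dihydroxy-6,7,8-trimethoxy-4H-chromen-4-one (target)
Conditions: BCl3 (6 equiv), CH2Cl2, −78 → 0 °C; then H2O
Reagents that add atoms: none
Why: Chelation-controlled Lewis acid ether cleavage, in which boron held at the C4 carbonyl activates only the peri C5 methoxy group for chloride attack at methyl, should leave the C6, C7 and C8 methyl ethers intact at or below 0 °C, as in the selective 5-O-demethylation of polymethoxyflavones.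

Compound list

1 | 1,2,3,4-tetramethoxybenzene | COc1ccc(OC)c(OC)c1OC | starting material
2 | 2,3,4,5-tetramethoxyphenyllithium | [Li]c1cc(OC)c(OC)c(OC)c1OC | intermediate
3 | lithium trimethoxy(2,3,4,5-tetramethoxyphenyl)borate | [Li+].CO[B-](OC)(OC)c1cc(OC)c(OC)c(OC)c1OC | intermediate
4 | 2,3,4,5-tetramethoxyphenol | COc1cc(O)c(OC)c(OC)c1OC | intermediate
5 | 1,2,3,4-tetramethoxy-5-(methoxymethoxy)benzene | COCOc1cc(OC)c(OC)c(OC)c1OC | intermediate
6 | 2-(benzyloxy)-N-methoxy-N-methylacetamide | CON(C)C(=O)COCc1ccccc1 | starting material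
7 | [2-(methoxymethoxy)-3,4,5,6-tetramethoxyphenyl]lithium | COCOc1c([Li])c(OC)c(OC)c(OC)c1OC | intermediate
8 | lithium 2-(benzyloxy)-1-[methoxy(methyl)amino]-1-[2-(methoxymethoxy)-3,4,5,6-tetramethoxyphenyl]ethan-1-olate | [Li+].[O-]C(COCc1ccccc1)(N(C)OC)c1c(OCOC)c(OC)c(OC)c(OC)c1OC | intermediate
9 | 2-(benzyloxy)-1-[2-(methoxymethoxy)-3,4,5,6-tetramethoxyphenyl]ethan-1-one | COCOc1c(OC)c(OC)c(OC)c(OC)c1C(=O)COCc1ccccc1 | intermediate
10 | ethyl 2,2-diethoxyacetate | CCOC(=O)C(OCC)OCC | starting material
11 | 2-(benzyloxy)-4,4-diethoxy-1-[2-(methoxymethoxy)-3,4,5,6-tetramethoxyphenyl]butane-1,3-dione | COCOc1c(OC)c(OC)c(OC)c(OC)c1C(=O)C(OCc1ccccc1)C(=O)C(OCC)OCC | intermediate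
12 | 3-(benzyloxy)-2-(diethoxymethyl)-5,6,7,8-tetramethoxy-4H-chromen-4-one | COc1c(OC)c(OC)c2c(=O)c(OCc3ccccc3)c(C(OCC)OCC)oc2c1OC | intermediate
13 | 3-(benzyloxy)-5,6,7,8-tetramethoxy-4-oxo-4H-chromene-2-carbaldehyde | COc1c(OC)c(OC)c2c(=O)c(OCc3ccccc3)c(C=O)oc2c1OC | intermediate
14 | 3-(benzyloxy)-2-(2-diazoethenyl)-5,6,7,8-tetramethoxy-4H-chromen-4-one | COc1c(OC)c(OC)c2c(=O)c(OCc3ccccc3)c(C=C=[N+]=[N-])oc2c1OC | intermediate
15 | 3-(benzyloxy)-2-ethynyl-5,6,7,8-tetramethoxy-4H-chromen-4-one | COc1c(OC)c(OC)c2c(=O)c(OCc3ccccc3)c(C#C)oc2c1OC | intermediate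
16 | succinic anhydride | O=C1CCC(=O)O1 | starting material
17 | 2,5-bis(trimethylsilyloxy)furan | C[Si](C)(C)Oc1ccc(O[Si](C)(C)C)o1 | intermediate
18 | 3-(benzyloxy)-2-[1,4-bis(trimethylsilyloxy)-7-oxabicyclo[2.2.1]hepta-2,5-dien-2-yl]-5,6,7,8-tetramethoxy-4H-chromen-4-one (racemate, one enantiomer drawn) | COc1c(OC)c(OC)c2c(=O)c(OCc3ccccc3)c(C3=C[C@]4(O[Si](C)(C)C)C=C[C@@]3(O[Si](C)(C)C)O4)oc2c1OC | intermediate
19 | 2-[3-(benzyloxy)-5,6,7,8-tetramethoxy-4-oxo-4H-chromen-2-yl]-1,4-benzoquinone | COc1c(OC)c(OC)c2c(=O)c(OCc3ccccc3)c(C3=CC(=O)C=CC3=O)oc2c1OC | intermediate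
20 | 3-(benzyloxy)-2-(2,5-dihydroxyphenyl)-5,6,7,8-tetramethoxy-4H-chromen-4-one | COc1c(OC)c(OC)c2c(=O)c(OCc3ccccc3)c(-c3cc(O)ccc3O)oc2c1OC | intermediate
21 | 2-(2,5-dihydroxyphenyl)-3-hydroxy-5,6,7,8-tetramethoxy-4H-chromen-4-one | COc1c(OC)c(OC)c2c(=O)c(O)c(-c3cc(O)ccc3O)oc2c1OC | intermediate
22 | 2-(2,5-dihydroxyphenyl)-3,5-dihydroxy-6,7,8-trimethoxy-4H-chromen-4-one | COc1c(OC)c(O)c2c(=O)c(O)c(-c3cc(O)ccc3O)oc2c1OC | target

Total step count: 9. Longest linear sequence: 8 steps (steps 1–5 and 7–9; step 6 prepares the diene).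

Steps most likely to fail

Step 7. The cycloaddition to the only moderately activated terminal alkyne may be slower than thermal or hydrolytic loss of the diene, and the quinone, once released, may be consumed by a second cycloaddition with diene still present. The fallback builds ring B by classical acylation instead; it sets out from 9 and comes back at 21. The lithium enolate of 9 (LiN(SiMe3)2, toluene/THF, −78 °C) would be C-acylated with 2,5-bis(benzyloxy)benzoyl chloride F1, made from the purchasable acid with (COCl)2 and catalytic DMF, to give 1-[2,5-bis(benzyloxy)phenyl]-2-(benzyloxy)-3-[2-(methoxymethoxy)-3,4,5,6-tetramethoxyphenyl]propane-1,3-dione F2. Treatment with 3 M aq. HCl in THF at 55 °C should remove the MOM group and close the pyranone to 3-(benzyloxy)-2-[2,5-bis(benzyloxy)phenyl]-5,6,7,8-tetramethoxy-4H-chromen-4-one F3. Hydrogenolysis of the three benzyl ethers (H2, Pd/C) would then give 21, which continues with step 9.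

Step 5. Methoxide may attack C2 of the electron-poor chromone aldehyde and open the pyranone ring, or methanol may add in conjugate fashion to the enynone product. The fallback brings the alkyne in as an acyl unit and avoids the aldehyde; it sets out from 9 and comes back at 15. The lithium enolate of 9 would be acylated with 3-(triisopropylsilyl)prop-2-ynoyl chloride F4, made from the commercial acid with (COCl)2, to give 2-(benzyloxy)-1-[2-(methoxymethoxy)-3,4,5,6-tetramethoxyphenyl]-5-(triisopropylsilyl)pent-4-yne-1,3-dione F5. TsOH·H2O in wet THF at 50 °C should remove the MOM group and cyclodehydrate to 3-(benzyloxy)-5,6,7,8-tetramethoxy-2-[(triisopropylsilyl)ethynyl]-4H-chromen-4-one F6, the bulky silyl group blocking attack at the alkyne terminus. Desilylation with TBAF buffered by AcOH in THF at 0 °C would give 15.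

Step 4. Condensation of the hindered α-benzyloxy enolate with the dialkoxy ester may stall, or slow acetal hydrolysis may force longer acid exposure and erode the benzyl ether. The fallback uses the more electrophilic oxalate and adjusts the oxidation level afterwards; it sets out from 9 and comes back at 13. Claisen condensation of 9 with diethyl oxalate (LiN(SiMe3)2, THF) would give ethyl 3-(benzyloxy)-4-[2-(methoxymethoxy)-3,4,5,6-tetramethoxyphenyl]-2,4-dioxobutanoate F7. HCl in EtOH at 60 °C should then deliver ethyl 3-(benzyloxy)-5,6,7,8-tetramethoxy-4-oxo-4H-chromene-2-carboxylate F8. NaBH4 in EtOH/THF at 0 °C should reduce the activated ester in preference to the vinylogous-ester carbonyl, giving 3-(benzyloxy)-2-(hydroxymethyl)-5,6,7,8-tetramethoxy-4H-chromen-4-one F9. Oxidation with Dess–Martin periodinane in CH2Cl2 would return aldehyde 13.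

Further compounds

F1 | step 7 | 2,5-bis(benzyloxy)benzoyl chloride | O=C(Cl)c1cc(OCc2ccccc2)ccc1OCc1ccccc1
F2 | step 7 | 1-[2,5-bis(benzyloxy)phenyl]-2-(benzyloxy)-3-[2-(methoxymethoxy)-3,4,5,6-tetramethoxyphenyl]propane-1,3-dione | COCOc1c(OC)c(OC)c(OC)c(OC)c1C(=O)C(OCc1ccccc1)C(=O)c1cc(OCc2ccccc2)ccc1OCc1ccccc1
F3 | step 7 | 3-(benzyloxy)-2-[2,5-bis(benzyloxy)phenyl]-5,6,7,8-tetramethoxy-4H-chromen-4-one | COc1c(OC)c(OC)c2c(=O)c(OCc3ccccc3)c(-c3cc(OCc4ccccc4)ccc3OCc3ccccc3)oc2c1OC
F4 | step 5 | 3-(triisopropylsilyl)prop-2-ynoyl chloride | CC(C)[Si](C#CC(=O)Cl)(C(C)C)C(C)C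
F5 | step 5 | 2-(benzyloxy)-1-[2-(methoxymethoxy)-3,4,5,6-tetramethoxyphenyl]-5-(triisopropylsilyl)pent-4-yne-1,3-dione | COCOc1c(OC)c(OC)c(OC)c(OC)c1C(=O)C(OCc1ccccc1)C(=O)C#C[Si](C(C)C)(C(C)C)C(C)C
F6 | step 5 | 3-(benzyloxy)-5,6,7,8-tetramethoxy-2-[(triisopropylsilyl)ethynyl]-4H-chromen-4-one | COc1c(OC)c(OC)c2c(=O)c(OCc3ccccc3)c(C#C[Si](C(C)C)(C(C)C)C(C)C)oc2c1OC
F7 | step 4 | ethyl 3-(benzyloxy)-4-[2-(methoxymethoxy)-3,4,5,6-tetramethoxyphenyl]-2,4-dioxobutanoate | CCOC(=O)C(=O)C(OCc1ccccc1)C(=O)c1c(OCOC)c(OC)c(OC)c(OC)c1OC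
F8 | step 4 | ethyl 3-(benzyloxy)-5,6,7,8-tetramethoxy-4-oxo-4H-chromene-2-carboxylate | COc1c(OC)c(OC)c2c(=O)c(OCc3ccccc3)c(C(=O)OCC)oc2c1OC
F9 | step 4 | 3-(benzyloxy)-2-(hydroxymethyl)-5,6,7,8-tetramethoxy-4H-chromen-4-one | COc1c(OC)c(OC)c2c(=O)c(OCc3ccccc3)c(CO)oc2c1OC
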